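In this closed, stirred vessel the solid reagent feeds partner into solution, and each catalytic turn takes one partner and one substrate of either hand to product.

in all of them: left-handed substrate 0.017 M; right-handed substrate 0.017 M; catalyst 1.3 mol%; added ligand 0.13 mM

| charge | solid reagent | remark | time |
|---|---|---|---|
| eta | 0.40 equiv | run made earlier |  |
| beta | 1.6 equiv | run made earlier |  |
| Wednesday's | 0.800 equiv |  | 8.0 min |
| Friday's | 0.800 equiv |  | 12 min |

| run | time / min | left-handed substrate / % | left-handed product / % | right-handed substrate / % | right-handed product / % |
|---|---|---|---|---|---|
| eta | 2.50 | 48.5 | 3.6 | 48.0 | 2.5 |
| eta | 5.00 | 43.6 | 7.9 | 46.5 | 2.8 |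
| eta | 8.00 | 39.1 | 12.5 | 45.0 | 6.0 |
| eta | 10.0 | 37.5 | 14.3 | 43.3 | 8.3 |
| beta | 1.33 | 48.5 | 0.8 | 49.3 | 0.2 |
| beta | 3.00 | 44.9 | 1.8 | 47.7 | 2.0 |
| beta | 6.00 | 42.0 | 9.6 | 45.2 | 6.6 |
| beta | 10.0 | 34.6 | 14.3 | 41.7 | 7.1 |

(readings scatter by 1 percentage point)

- catalyst is single-handed; left-handed substrate and right-handed substrate are mirror images of each other, charged as a racemate, each of them at the stated concentration
- given per volume of solution although it is solid: solid reagent
- what may be going on: partner + catalyst + left-handed substrate -> catalyst + left-handed product; partner + catalyst + right-handed substrate -> catalyst + right-handed product; catalyst + added ligand <-> idle complex; solid reagent <-> partner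
- at the start none of the solid reagent is in solution

1. which of these there is most of at the end, counted by the substrate in it, Wednesday's (left-handed substrate / right-handed substrate / right-handed product / left-handed product)
2. which of these there is most of at the end, counted by the substrate in it, Friday's (left-handed substrate / right-handed substrate / right-handed product / left-handed product)
3. the largest of these amounts at the end, in percent of the left-handed substrate and right-handed substrate together charged, Wednesday's
4. the largest of these amounts at the end, in percent of the left-handed substrate and right-handed substrate together charged, Friday's

What I carry is the right-handed share: the part of all product formed that is right-handed product. The last readings of both runs give 35.0 %.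

First I ask where the flask ends. A charge of 0.800 equiv allows products totalling 40.0 % of the substrates charged, and the eta charge allows 20.0 %. The last eta reading sums to 22.6 %, more than that allowance, though the sum carries the scatter of two readings, so I leave it out of the pace and use the eta reading at 8.00 min. With the last beta reading, this gives a mean pace of 0.0223 /min of the charge, although the solid charges are 0.40 equiv and 1.6 equiv. Over Friday's 12 min this pace reckons 26.8 % of products, which is less than the allowance, so I keep the pace constant.

Share times pace gives right-handed substrate of 43.8 % for Wednesday's and 40.6 % for Friday's. The substrate column, a different set of readings, gives a mean loss of 0.00727 /min, hence 44.2 % and 41.3 %. On Friday's the two routes part by 0.70 percentage points, while one reading scatters by 1 point, so the readings can't tell them apart. I commit to the share route. Since the share stands below 0.5, I reckon right-handed substrate above left-handed substrate, and my 26.8 % of both products together on Friday's is less than its 40.6 %.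

The forecast names right-handed substrate for Wednesday's and right-handed substrate for Friday's, at 44.3 % and 41.2 %, slightly above my figures. Its ground for the pace: “This suggests dissolution or saturation limits the partner supply, not the amount of solid charged.”

The flask gives right-handed substrate at 43.5 % on Wednesday's and right-handed substrate at 40.2 % on Friday's, so the forecast stands. At the asked times, 46.2 % of Wednesday's solid reagent and 23.8 % of Friday's remain undissolved. Applied to Friday's products, 26.9 % together, the share gives 9.43 % of right-handed product, and the flask holds 9.82 %.

    partner + catalyst + left-handed substrate → catalyst + left-handed product (k = 2.30 × 10⁵ /M²/min)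
    partner + catalyst + right-handed substrate → catalyst + right-handed product (k = 1.20 × 10⁵ /M²/min)
    catalyst + added ligand ⇌ idle complex, settled at all times (K = 11000 /M)
    solid reagent ⇌ partner, rate k4*(cs4 - [partner]) while solid is left; crystals form when [partner] > cs4 (solubility = 2.00 mM, k = 0.930 /min)

Wednesday's charge read at 30 min lies past the 18.0 min that allowance and pace give, so I take the solid reagent as the limiting reagent there and let the products stop at the allowance, and the share then gives 36.0 % of right-handed substrate. The flask gives 34.9 %, with 0.014 % of the solid reagent's charge left.

The data are simulated for an exercise; noise was put on by code.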